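**Retrosynthetic overview**
- The target comes from C2 methylation and desilylation of a hexacyclic keto lactone; lactone ring D and the C19 configuration come from a retro-aldol/aldol equilibration trapped by δ-lactonisation.
- Ring E (C13–C14) is closed by Pd-catalysed intramolecular ketone α-alkenylation, followed by an exo Michael addition to methyl acrylate (C14). Cyclopentene F arrives intact from a ketoreductase-derived (R)-2-bromocyclopentenol via Johnson–Claisen rearrangement (C9).
- The C6–C7 bond is made by lactam-enolate alkylation of an A/B/C tricyclic lactam; C6 is corrected when the lactam is reduced through its enamine.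
- Rings B and C are formed by aldol condensation, then copper hydride reductive aldol, of an N-acyl pyrrolidin-3-one (ring A, bought as its ketal) carrying the C22 quaternary centre.
- C22 comes from chiral phosphoric acid desymmetrisation of a prochiral hydroxy malonate. Ring order: F and A (preformed), B, C, E, D.

Assumption: locants C1–C24 (N4, O18) in late intermediates follow the atom order of the target SMILES: C1 methyl; C2; C3; N4; C5; C6; C7; C8; C9; C10; C11; C12=C13; C14; C15; C16; C17 (lactone C=O); O18; C19; C20; C21; C22; C23 (CH2OH); C24 (ketone).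
Assumption: an (R)-selective ketoreductase for 3 and the TRIP enantiomer that gives (R)-16 are found by routine screening.

**Step 1**
Reactants: 1 cyclopent-2-en-1-one
Product: 3 2-bromocyclopent-2-en-1-one, via dibromoketone 2 (not isolated)
Conditions: Br2, CH2Cl2, 0 °C; then Et3N, 0 °C to rt
Reagents that add atoms: bromine, BrBr
Why: Bromination–dehydrobromination (addition of Br2 to the enone, then E1cB loss of HBr) gives the α-bromoenone; no stereocentre is formed.

**Step 2**
Reactants: 3 2-bromocyclopent-2-en-1-one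
Product: 4 (R)-2-bromocyclopent-2-en-1-ol
Conditions: ketoreductase (KRED), NADP+ (cat.), iPrOH, phosphate buffer pH 7, 30 °C
Reagents that add atoms: none
Why: Enzymatic asymmetric ketone reduction by a ketoreductase (NADPH-dependent alcohol dehydrogenase, cofactor recycled by iPrOH) delivers hydride to one carbonyl face and sets the carbinol centre that later becomes C9.

**Step 3**
Reactants: 4 (R)-2-bromocyclopent-2-en-1-ol; 5 triethyl orthoacetate
Product: 7 ethyl (R)-2-(2-bromocyclopent-2-en-1-yl)acetate, via ketene acetal 6 (not isolated)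
Conditions: MeC(OEt)3 (5 equiv), EtCO2H (cat.), 140 °C, EtOH distilled off
Reagents that add atoms: triethyl orthoacetate 5, CC(OCC)(OCC)OCC
Why: Johnson–Claisen rearrangement; the suprafacial [3,3] shift transfers the carbinol chirality to C9 and leaves the C12=C13 vinyl bromide.

**Step 4**
Reactants: 7 ethyl (R)-2-(2-bromocyclopent-2-en-1-yl)acetate
Product: 8 (R)-2-(2-bromocyclopent-2-en-1-yl)ethan-1-ol
Conditions: DIBAL-H (2.5 equiv), CH2Cl2, −78 to 0 °C
Reagents that add atoms: none
Why: Hydride reduction of the ester to the primary alcohol; the vinyl bromide and C9 are untouched.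

**Step 5**
Reactants: 8 (R)-2-(2-bromocyclopent-2-en-1-yl)ethan-1-ol
Product: 9 (R)-1-bromo-5-(2-iodoethyl)cyclopent-1-ene
Conditions: I2, PPh3, imidazole, CH2Cl2, 0 °C
Reagents that add atoms: iodine, II
Why: Appel-type iodination of the primary alcohol (SN2 on the alkoxyphosphonium ion) gives the C7 electrophile.

**Step 6**
Reactants: 10 di-tert-butyl malonate; 11 allyl bromide
Product: 12 di-tert-butyl 2-allylmalonate
Conditions: NaH, THF, 0 °C to rt
Reagents that add atoms: allyl bromide 11, C=CCBr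
Why: Malonate alkylation (SN2) installs the arm that becomes C6–C5.

**Step 7**
Reactants: 12 di-tert-butyl 2-allylmalonate; 13 (2-bromoethoxy)(tert-butyl)dimethylsilane
Product: 14 di-tert-butyl 2-allyl-2-{2-[(tert-butyldimethylsilyl)oxy]ethyl}malonate
Conditions: NaH, NaI (cat.), DMF, 60 °C
Reagents that add atoms: (2-bromoethoxy)(tert-butyl)dimethylsilane 13, BrCCO[Si](C)(C)C(C)(C)C
Why: Second malonate alkylation installs the C14–C19–O arm and makes the prochiral quaternary carbon C22.

**Step 8**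
Reactants: 14 silyl ether diester
Product: 15 di-tert-butyl 2-allyl-2-(2-hydroxyethyl)malonate
Conditions: HF·pyridine, THF, 0 °C
Reagents that add atoms: none
Why: Fluoride desilylation under buffered conditions frees the alcohol without background lactonisation of the hindered tert-butyl esters.

**Step 9**
Reactants: 15 di-tert-butyl 2-allyl-2-(2-hydroxyethyl)malonate
Product: 16 tert-butyl (R)-3-allyl-2-oxotetrahydrofuran-3-carboxylate
Conditions: TRIP chiral phosphoric acid (5 mol%), PhMe, 35 °C
Reagents that add atoms: none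
Why: Brønsted acid-catalysed enantioselective desymmetrising lactonisation; the chiral phosphoric acid differentiates the two enantiotopic esters and so sets the C22 quaternary stereocentre.

**Step 10**
Reactants: 16 lactone tert-butyl ester
Product: 17 (S)-3-allyl-2-oxotetrahydrofuran-3-carboxylic acid
Conditions: TFA, CH2Cl2, 0 °C to rt
Reagents that add atoms: none
Why: Acidolysis of the tert-butyl ester (E1 loss of isobutene) leaves the lactone intact.

**Step 11**
Reactants: 17 lactone acid
Product: 18 (S)-3-allyl-3-(hydroxymethyl)dihydrofuran-2(3H)-one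
Conditions: BH3·SMe2, THF, 0 °C; MeOH quench
Reagents that add atoms: none
Why: Chemoselective borane reduction of the carboxylic acid in the presence of the lactone gives C23 at the alcohol level.

**Step 12**
Reactants: 18 hydroxymethyl lactone
Product: 19 (S)-3-allyl-3-{[(tert-butyldiphenylsilyl)oxy]methyl}dihydrofuran-2(3H)-one
Conditions: TBDPSCl, imidazole, DMF, rt
Reagents that add atoms: tert-butyl(chloro)diphenylsilane, CC(C)(C)[Si](Cl)(c1ccccc1)c1ccccc1
Why: Silylation protects the C23 alcohol until the last step.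

**Step 13**
Reactants: 19 allyl lactone
Product: 21 2-[(R)-3-{[(tert-butyldiphenylsilyl)oxy]methyl}-2-oxotetrahydrofuran-3-yl]acetic acid, via aldehyde 20 (not isolated)
Conditions: OsO4 (1 mol%), Oxone, DMF, rt
Reagents that add atoms: potassium peroxymonosulfate (Oxone), [K+].[O-]S(=O)(=O)OO; water, O
Why: Osmium-catalysed oxidative cleavage of the terminal alkene to the carboxylic acid, one carbon shorter, gives C5 at the acid level.

**Step 14**
Reactants: 21 lactone acid; 22 1,4-dioxa-7-azaspiro[4.4]nonane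
Product: 23 (R)-3-{[(tert-butyldiphenylsilyl)oxy]methyl}-3-[2-(1,4-dioxa-7-azaspiro[4.4]nonan-7-yl)-2-oxoethyl]dihydrofuran-2(3H)-one
Conditions: EDC·HCl, HOBt, iPr2NEt, CH2Cl2, rt
Reagents that add atoms: 1,4-dioxa-7-azaspiro[4.4]nonane 22, C1CC2(CN1)OCCO2
Why: Carbodiimide amide coupling forms the N4–C5 bond and brings in ring A as its ketal.

**Step 15**
Reactants: 23 amide lactone
Product: 24 lactol 2-[(3R)-3-{[(tert-butyldiphenylsilyl)oxy]methyl}-2-hydroxytetrahydrofuran-3-yl]-1-(1,4-dioxa-7-azaspiro[4.4]nonan-7-yl)ethan-1-one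
Conditions: DIBAL-H (1.2 equiv), CH2Cl2, −78 °C
Reagents that add atoms: none
Why: Partial reduction of the lactone stops at the lactol (masked C21 aldehyde, C19 alcohol); the tertiary amide does not react at −78 °C.

**Step 16**
Reactants: 24 ketal lactol
Product: 25 1-{2-[(3R)-3-{[(tert-butyldiphenylsilyl)oxy]methyl}-2-hydroxytetrahydrofuran-3-yl]acetyl}pyrrolidin-3-one
Conditions: PPTS, acetone/H2O, 50 °C
Reagents that add atoms: water, O
Why: Acid-catalysed ketal hydrolysis releases the ring A ketone, which acidifies C20.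

**Step 17**
Reactants: 25 keto lactol
Product: 27 (S)-7-(2-hydroxyethyl)-7-{[(tert-butyldiphenylsilyl)oxy]methyl}-2,3,6,7-tetrahydroindolizine-1,5-dione, via aldol adduct 26 (not isolated)
Conditions: K2CO3, MeOH, 45 °C
Reagents that add atoms: none
Why: Intramolecular aldol condensation of the C20 α-amido ketone carbon with the C21 aldehyde (open form of the lactol) closes six-membered ring B; attack from C2 would need an eight-membered ring.

**Step 18**
Reactants: 27 enone alcohol
Product: 28 2-[(S)-7-{[(tert-butyldiphenylsilyl)oxy]methyl}-1,5-dioxo-1,2,3,5,6,7-hexahydroindolizin-7-yl]acetaldehyde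
Conditions: Dess–Martin periodinane, NaHCO3, CH2Cl2, 0 °C to rt
Reagents that add atoms: none
Why: Dess–Martin oxidation of the primary C19 alcohol gives the aldehyde without touching the enamide enone.

**Step 19**
Reactants: 28 enone aldehyde
Product: 29 A/B/C tricyclic ketol (C5 lactam; C24 ketone; exo C19–OH; C22–CH2OTBDPS)
Conditions: [(Ph3P)CuH]6 (0.5 equiv), PhMe/THF, −40 °C to rt; aq NH4Cl
Reagents that add atoms: none
Why: Reductive aldol cyclisation with Stryker's reagent: conjugate hydride addition gives the copper enolate at C20 only, which adds 5-exo to the C19 aldehyde; the bicyclo[3.2.1] geometry fixes C20 (N4 cis to C6) and the chelated transition state places the C19–OH exo.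

**Step 20**
Reactants: 29 tricyclic ketol
Product: 30 C24 ethylene ketal of 29
Conditions: HOCH2CH2OH, HC(OEt)3, TsOH (cat.), CH2Cl2, rt
Reagents that add atoms: ethylene glycol, OCCO
Why: Ketalisation masks the C24 ketone, so that the lactam and later the C19 ketone are the only enolisable carbonyls.

**Step 21**
Reactants: 30 ketal ketol; 9 (R)-1-bromo-5-(2-iodoethyl)cyclopent-1-ene
Product: 31 C6-alkylated lactam (C7 chain on the exo face; C6 epimeric to the target)
Conditions: LDA (2.2 equiv), THF/DMPU, −78 to −30 °C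
Reagents that add atoms: iodide 9, ICC[C@H]1CCC=C1Br
Why: Alkylation of the alkoxide/lactam-enolate dianion forms C6–C7; the iodide enters axially from the open exo face, which gives the wrong C6 epimer that step 22 corrects.

**Step 22**
Reactants: 31 alkylated lactam
Product: 33 tertiary amine (C5 methylene; C6 as in the target), via enamine 32 (not isolated)
Conditions: IrCl(CO)(PPh3)2 (2 mol%), (Me2SiH)2O, PhMe, rt; then NaBH(OAc)3, AcOH, 0 °C
Reagents that add atoms: none
Why: Iridium-catalysed hydrosilylation of the tertiary lactam (Vaska's complex) and loss of silanol give the C5=C6 enamine; C-protonation from the exo face and iminium reduction make H6 axial and the C7 chain equatorial.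

**Step 23**
Reactants: 33 amino alcohol
Product: 34 C19 ketone
Conditions: Dess–Martin periodinane, NaHCO3, CH2Cl2, rt
Reagents that add atoms: none
Why: Dess–Martin oxidation of the hindered secondary alcohol gives a ketone that can enolise only towards C14, because C20 is quaternary.

**Step 24**
Reactants: 34 bromo ketone
Product: 35 pentacyclic ketone (ring E closed; C14–H; C13 endo)
Conditions: Pd2(dba)3 (5 mol%), DtBPF (12 mol%), NaOtBu, PhMe, 70 °C
Reagents that add atoms: none
Why: Intramolecular palladium-catalysed ketone α-alkenylation (enolate/vinyl bromide coupling) forms C13–C14; the equatorial C6 tether reaches only the endo face of C14, so ring E is fused as in the target.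

**Step 25**
Reactants: 35 pentacyclic ketone; 36 methyl acrylate
Product: 37 Michael adduct (C14 quaternary; exo CH2CH2CO2Me)
Conditions: methyl acrylate, DBU (cat.), MeCN, 0 °C to rt
Reagents that add atoms: methyl acrylate 36, C=CC(=O)OC
Why: Michael addition of the allyl-stabilised enolate at its α-carbon from the exo face (ring E covers the endo face) creates the C14 quaternary centre with C15 exo and keeps C12=C13 in place.

**Step 26**
Reactants: 37 keto ester
Product: 38 endo C19 alcohol
Conditions: NaBH4, MeOH, 0 °C to rt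
Reagents that add atoms: none
Why: Borohydride reduction of the C19 ketone from the more open exo face gives mainly the endo alcohol; C19 is corrected in step 28.

**Step 27**
Reactants: 38 ketal alcohol
Product: 39 ketol (C24 ketone; endo C19–OH)
Conditions: TFA/H2O (9:1), 0 °C to rt
Reagents that add atoms: water, O
Why: Acid hydrolysis of the ketal restores the ring A ketone; the endo alcohol cannot lactonise.

**Step 28**
Reactants: 39 ketol ester
Product: 42 hexacyclic keto lactone (C2 unsubstituted; C23 OTBDPS), via keto aldehyde 40 (not isolated), via exo-hydroxy ester 41 (not isolated)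
Conditions: DBU, PhMe, 4 Å MS, 80 °C
Reagents that add atoms: none
Why: Retro-aldol/aldol equilibration of the β-hydroxy ketone epimerises C19, and only the exo alkoxide, cis to the C15 chain, is removed by irreversible δ-lactonisation.

**Step 29**
Reactants: 42 keto lactone
Product: 43 O-TBDPS ether of the target
Conditions: LiHMDS (1.05 equiv), THF, −78 °C; MeI, −78 to −40 °C
Reagents that add atoms: iodomethane, CI
Why: Kinetic enolate methylation at C2, the only enolisable position of the ketone, occurs anti to the C19 bridge and puts the methyl cis to C21, which should also be the thermodynamic epimer.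

**Step 30**
Reactants: 43 silyl ether
Product: 44 target CNP0180795.1
Conditions: HF·pyridine, THF/pyridine, 0 °C to rt
Reagents that add atoms: none
Why: Fluoride desilylation frees the C23 primary alcohol without affecting the lactone, ketone or amine.

**Compound list**
1 | cyclopent-2-en-1-one | O=C1CCC=C1 | starting material
2 | trans-2,3-dibromocyclopentan-1-one (racemic) | O=C1CCC(Br)C1Br | intermediate
3 | 2-bromocyclopent-2-en-1-one | O=C1CCC=C1Br | intermediate
4 | (R)-2-bromocyclopent-2-en-1-ol | O[C@@H]1CCC=C1Br | intermediate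
5 | triethyl orthoacetate | CC(OCC)(OCC)OCC | starting material
6 | (R)-1-bromo-5-[(1-ethoxyethenyl)oxy]cyclopent-1-ene (ketene acetal) | C=C(OCC)O[C@@H]1CCC=C1Br | intermediate
7 | ethyl (R)-2-(2-bromocyclopent-2-en-1-yl)acetate | CCOC(=O)C[C@H]1CCC=C1Br | intermediate
8 | (R)-2-(2-bromocyclopent-2-en-1-yl)ethan-1-ol | OCC[C@H]1CCC=C1Br | intermediate
9 | (R)-1-bromo-5-(2-iodoethyl)cyclopent-1-ene | ICC[C@H]1CCC=C1Br | intermediate
10 | di-tert-butyl malonate | CC(C)(C)OC(=O)CC(=O)OC(C)(C)C | starting material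
11 | allyl bromide | C=CCBr | starting material
12 | di-tert-butyl 2-allylmalonate | C=CCC(C(=O)OC(C)(C)C)C(=O)OC(C)(C)C | intermediate
13 | (2-bromoethoxy)(tert-butyl)dimethylsilane | BrCCO[Si](C)(C)C(C)(C)C | starting material
14 | di-tert-butyl 2-allyl-2-{2-[(tert-butyldimethylsilyl)oxy]ethyl}malonate | C=CCC(CCO[Si](C)(C)C(C)(C)C)(C(=O)OC(C)(C)C)C(=O)OC(C)(C)C | intermediate
15 | di-tert-butyl 2-allyl-2-(2-hydroxyethyl)malonate | C=CCC(CCO)(C(=O)OC(C)(C)C)C(=O)OC(C)(C)C | intermediate
16 | tert-butyl (R)-3-allyl-2-oxotetrahydrofuran-3-carboxylate | O=C1OCC[C@@]1(CC=C)C(=O)OC(C)(C)C | intermediate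
17 | (S)-3-allyl-2-oxotetrahydrofuran-3-carboxylic acid | O=C1OCC[C@@]1(CC=C)C(=O)O | intermediate
18 | (S)-3-allyl-3-(hydroxymethyl)dihydrofuran-2(3H)-one | O=C1OCC[C@@]1(CC=C)CO | intermediate
19 | (S)-3-allyl-3-{[(tert-butyldiphenylsilyl)oxy]methyl}dihydrofuran-2(3H)-one | O=C1OCC[C@@]1(CC=C)CO[Si](c1ccccc1)(c1ccccc1)C(C)(C)C | intermediate
20 | 2-[(R)-3-{[(tert-butyldiphenylsilyl)oxy]methyl}-2-oxotetrahydrofuran-3-yl]acetaldehyde | O=C1OCC[C@@]1(CC=O)CO[Si](c1ccccc1)(c1ccccc1)C(C)(C)C | intermediate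
21 | 2-[(R)-3-{[(tert-butyldiphenylsilyl)oxy]methyl}-2-oxotetrahydrofuran-3-yl]acetic acid | O=C1OCC[C@@]1(CC(=O)O)CO[Si](c1ccccc1)(c1ccccc1)C(C)(C)C | intermediate
22 | 1,4-dioxa-7-azaspiro[4.4]nonane | C1CC2(CN1)OCCO2 | starting material
23 | (R)-3-{[(tert-butyldiphenylsilyl)oxy]methyl}-3-[2-(1,4-dioxa-7-azaspiro[4.4]nonan-7-yl)-2-oxoethyl]dihydrofuran-2(3H)-one | O=C1OCC[C@@]1(CC(=O)N1CCC2(C1)OCCO2)CO[Si](c1ccccc1)(c1ccccc1)C(C)(C)C | intermediate
24 | 2-[(3R)-3-{[(tert-butyldiphenylsilyl)oxy]methyl}-2-hydroxytetrahydrofuran-3-yl]-1-(1,4-dioxa-7-azaspiro[4.4]nonan-7-yl)ethan-1-one (lactol, both anomers) | OC1OCC[C@@]1(CC(=O)N1CCC2(C1)OCCO2)CO[Si](c1ccccc1)(c1ccccc1)C(C)(C)C | intermediate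
25 | 1-{2-[(3R)-3-{[(tert-butyldiphenylsilyl)oxy]methyl}-2-hydroxytetrahydrofuran-3-yl]acetyl}pyrrolidin-3-one | OC1OCC[C@@]1(CC(=O)N1CCC(=O)C1)CO[Si](c1ccccc1)(c1ccccc1)C(C)(C)C | intermediate
26 | (7R)-8-hydroxy-7-(2-hydroxyethyl)-7-{[(tert-butyldiphenylsilyl)oxy]methyl}hexahydroindolizine-1,5-dione (aldol adduct, C8/C8a epimers) | OCC[C@]1(CO[Si](c2ccccc2)(c2ccccc2)C(C)(C)C)CC(=O)N2CCC(=O)C2C1O | intermediate
27 | (S)-7-(2-hydroxyethyl)-7-{[(tert-butyldiphenylsilyl)oxy]methyl}-2,3,6,7-tetrahydroindolizine-1,5-dione | OCC[C@]1(CO[Si](c2ccccc2)(c2ccccc2)C(C)(C)C)CC(=O)N2CCC(=O)C2=C1 | intermediate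
28 | 2-[(S)-7-{[(tert-butyldiphenylsilyl)oxy]methyl}-1,5-dioxo-1,2,3,5,6,7-hexahydroindolizin-7-yl]acetaldehyde | O=CC[C@]1(CO[Si](c2ccccc2)(c2ccccc2)C(C)(C)C)CC(=O)N2CCC(=O)C2=C1 | intermediate
29 | A/B/C tricyclic ketol: 2-azabicyclo[3.2.1]octan-3-one (N4, C5=O, C6H2, C22, C14H2, C19, C20, C21) fused at N4–C20 to a pyrrolidin-3-one (C24=O); exo C19–OH; C22–CH2OTBDPS | O=C1CCN2C(=O)C[C@@]3(CO[Si](c4ccccc4)(c4ccccc4)C(C)(C)C)C[C@H](O)[C@@]12C3 | intermediate
30 | C24 ethylene ketal of 29 | C12(OCCO1)CCN3C(=O)C[C@@]4(CO[Si](c5ccccc5)(c5ccccc5)C(C)(C)C)C[C@H](O)[C@@]23C4 | intermediate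
31 | 30 carrying the 2-[(S)-2-bromocyclopent-2-en-1-yl]ethyl chain at C6 on the exo (axial) face | C12(OCCO1)CCN3C(=O)[C@H](CC[C@H]5CCC=C5Br)[C@@]4(CO[Si](c6ccccc6)(c6ccccc6)C(C)(C)C)C[C@H](O)[C@@]23C4 | intermediate
32 | C5=C6 enamine from 31 (lactam carbonyl removed; shown as the free C19 alcohol) | C12(OCCO1)CCN3C=C(CC[C@H]5CCC=C5Br)[C@@]4(CO[Si](c6ccccc6)(c6ccccc6)C(C)(C)C)C[C@H](O)[C@@]23C4 | intermediate
33 | tertiary amine: C5 methylene; C6–H axial (exo) with the C7 chain equatorial; exo C19–OH; C24 ketal | C12(OCCO1)CCN3C[C@@H](CC[C@H]5CCC=C5Br)[C@@]4(CO[Si](c6ccccc6)(c6ccccc6)C(C)(C)C)C[C@H](O)[C@@]23C4 | intermediate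
34 | C19 ketone of 33 | C12(OCCO1)CCN3C[C@@H](CC[C@H]5CCC=C5Br)[C@@]4(CO[Si](c6ccccc6)(c6ccccc6)C(C)(C)C)CC(=O)[C@@]23C4 | intermediate
35 | pentacyclic ketone: rings A, B, C, E, F; C13 endo on C14 (C14–H exo); C19 ketone; C24 ketal; C23 OTBDPS | C1CN2C[C@H]3CC[C@H]4CCC=C4[C@H]5C(=O)[C@@]2(C[C@@]35CO[Si](c6ccccc6)(c6ccccc6)C(C)(C)C)C17OCCO7 | intermediate
36 | methyl acrylate | C=CC(=O)OC | starting material
37 | 35 with an exo 3-methoxy-3-oxopropyl group on C14 (C14 quaternary) | C1CN2C[C@H]3CC[C@H]4CCC=C4[C@@]5(CCC(=O)OC)C(=O)[C@@]2(C[C@@]35CO[Si](c6ccccc6)(c6ccccc6)C(C)(C)C)C17OCCO7 | intermediate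
38 | endo C19 alcohol of 37 | C1CN2C[C@H]3CC[C@H]4CCC=C4[C@@]5(CCC(=O)OC)[C@@H](O)[C@@]2(C[C@@]35CO[Si](c6ccccc6)(c6ccccc6)C(C)(C)C)C17OCCO7 | intermediate
39 | C24 ketone of 38 (endo C19–OH ketol) | C1CN2C[C@H]3CC[C@H]4CCC=C4[C@@]5(CCC(=O)OC)[C@@H](O)[C@@]2(C[C@@]35CO[Si](c6ccccc6)(c6ccccc6)C(C)(C)C)C1=O | intermediate
40 | retro-aldol keto aldehyde: C19–C20 bond open; C19 formyl on C14; C20–H | C1CN2C[C@H]3CC[C@H]4CCC=C4[C@@](CCC(=O)OC)(C=O)[C@@]3(CO[Si](c5ccccc5)(c5ccccc5)C(C)(C)C)CC2C1=O | intermediate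
41 | exo C19–OH epimer of 39 | C1CN2C[C@H]3CC[C@H]4CCC=C4[C@@]5(CCC(=O)OC)[C@H](O)[C@@]2(C[C@@]35CO[Si](c6ccccc6)(c6ccccc6)C(C)(C)C)C1=O | intermediate
42 | hexacyclic keto lactone: target skeleton with C2 methylene and C23 OTBDPS | C1CN2C[C@H]3CC[C@H]4CCC=C4[C@@]45CCC(=O)O[C@@H]4[C@@]2(C[C@@]35CO[Si](c6ccccc6)(c6ccccc6)C(C)(C)C)C1=O | intermediate
43 | O-tert-butyldiphenylsilyl ether of the target | C[C@@H]1CN2C[C@H]3CC[C@H]4CCC=C4[C@@]45CCC(=O)O[C@@H]4[C@@]2(C[C@@]35CO[Si](c6ccccc6)(c6ccccc6)C(C)(C)C)C1=O | intermediate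
44 | CNP0180795.1 | C[C@@H]1CN2C[C@H]3CC[C@H]4CCC=C4[C@@]45CCC(=O)O[C@@H]4[C@@]2(C[C@@]35CO)C1=O | target

**Totals and risks**
Total step count: 30. Longest linear sequence: 25 steps (steps 6–30, from 10); the cyclopentene branch (steps 1–5) joins at step 21.

Three steps most likely to fail:

Step 19 (copper hydride reductive aldol). The fallback sets out from enone alcohol 27 and builds ring C stepwise instead of by a reductive aldol. Hydrogenation of the C20=C21 enamide bond (H2, Pd/C, EtOAc) gives the saturated keto lactam alcohol F1. Dess–Martin oxidation gives the keto aldehyde F2. Base-mediated intramolecular aldol addition of the C20 α-amido ketone carbon to the C19 aldehyde (DBU, CH2Cl2, 0 °C) then comes back to the route at ketol 29.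

Step 24 (Pd enolate alkenylation to the seven-membered ring). The fallback sets out from ketone 34 and closes ring E with a carbon radical instead of an organopalladium coupling. TESOTf/Et3N gives the C14=C19 triethylsilyl enol ether F3. Bu3SnH/AIBN (PhH, 80 °C, slow addition) generates the C13 vinyl radical, which adds 7-exo to C14 from the tether (endo) side and gives the C19 silyl ether F4. AcOH/THF/H2O frees the C19 alcohol F5. Dess–Martin oxidation comes back to the route at pentacyclic ketone 35.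

Step 28 (retro-aldol/aldol with lactone trapping). The fallback sets out from ketal alcohol 38 and epimerises C19 by reversible hydride transfer instead of C–C cleavage. Meerwein–Ponndorf–Verley/Oppenauer equilibration (Al(OiPr)3 cat., iPrOH/acetone, PhMe, 100 °C) with lactonisation of the exo alkoxide gives the ketal lactone F6. TFA/H2O removes the ketal and comes back to the route at keto lactone 42.

**Further compounds**
F1 | step 19 | (7S)-7-(2-hydroxyethyl)-7-{[(tert-butyldiphenylsilyl)oxy]methyl}hexahydroindolizine-1,5-dione (C8a epimers) | OCC[C@]1(CO[Si](c2ccccc2)(c2ccccc2)C(C)(C)C)CC(=O)N2CCC(=O)C2C1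
F2 | step 19 | 2-[(7S)-7-{[(tert-butyldiphenylsilyl)oxy]methyl}-1,5-dioxooctahydroindolizin-7-yl]acetaldehyde (C8a epimers) | O=CC[C@]1(CO[Si](c2ccccc2)(c2ccccc2)C(C)(C)C)CC(=O)N2CCC(=O)C2C1
F3 | step 24 | C14=C19 triethylsilyl enol ether of 34 | C12(OCCO1)CCN3C[C@@H](CC[C@H]5CCC=C5Br)[C@@]4(CO[Si](c6ccccc6)(c6ccccc6)C(C)(C)C)C=C(O[Si](CC)(CC)CC)[C@@]23C4
F4 | step 24 | ring E-closed C19 triethylsilyl ether (C19 epimers; C13 endo on C14) | C1CN2C[C@H]3CC[C@H]4CCC=C4[C@H]5C(O[Si](CC)(CC)CC)[C@@]2(C[C@@]35CO[Si](c6ccccc6)(c6ccccc6)C(C)(C)C)C17OCCO7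
F5 | step 24 | ring E-closed C19 alcohol (C19 epimers) | C1CN2C[C@H]3CC[C@H]4CCC=C4[C@H]5C(O)[C@@]2(C[C@@]35CO[Si](c6ccccc6)(c6ccccc6)C(C)(C)C)C17OCCO7
F6 | step 28 | C24 ethylene ketal of keto lactone 42 | C1CN2C[C@H]3CC[C@H]4CCC=C4[C@@]45CCC(=O)O[C@@H]4[C@@]2(C[C@@]35CO[Si](c6ccccc6)(c6ccccc6)C(C)(C)C)C17OCCO7
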